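**Assumption:** the SMILES is read as a (2S,3R)-trans-2,3-dihydrobenzofuran bearing a (3S,4R)-cis-3,4-dihydroxycyclohex-1-enyl group, i.e. a (1R,2S)-cyclohex-3-ene-1,2-diol; compounds 1, 4, 8 and 11 are taken as commercial. This route is a paper plan and has not been run.

## Retrosynthetic overview

1. Target ⇐ acid deprotection of 16. The dihydrofuran ring is closed last, at C3–C3a, by an aryllithium 5-exo opening of a terminal epoxide (Parham cyclization, inversion at C3).
2. The C2–O bond comes from SN2 opening (inversion) of a Sharpless vinyl epoxy alcohol by a 2-bromophenoxide. One epoxide therefore supplies both C2 and C3, and two inversions equal syn ArO/Ar addition across an E-alkene, giving the 2,3-trans ring.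
3. Epoxy alcohol 10 ⇐ Sharpless epoxidation of dienol 9 ⇐ cross-metathesis of vinylcyclohexene 7.
4. Cyclohexene ⇐ ring-closing enyne metathesis of 6; the cis-diol (C3′/C4′) is carried in from D-erythronolactone acetonide.
5. Ring order: dioxolane (chiral pool) → cyclohexene → oxirane (then relocated) → dihydrofuran; the arene is bought.

## Route

**Step 1**
Reactants: 1, (−)-2,3-O-isopropylidene-D-erythronolactone
Product: 2, 2,3-O-isopropylidene-D-erythrofuranose (lactol, anomer mixture)
Conditions: DIBAL-H (1.1 equiv), CH2Cl2, −78 °C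
Reagents that add atoms: none
Why: Partial hydride reduction of a γ-lactone to the lactol; the two carbinol stereocentres are untouched.

**Step 2**
Reactants: 2
Product: 3, [(4R,5S)-2,2-dimethyl-5-vinyl-1,3-dioxolan-4-yl]methanol
Conditions: Ph3PCH3Br, KOtBu, THF, 0 °C → rt
Reagents that add atoms: methyltriphenylphosphonium bromide, C[P+](c1ccccc1)(c1ccccc1)c1ccccc1.[Br-] (adds CH2)
Why: Wittig methylenation of the open-chain aldehyde tautomer turns the lactol carbon into the future C2′ and frees the primary OH; the cis-acetonide holds the α-centre.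

**Step 3**
Reactants: 3; 4, 1-(trimethylsilyl)propyne
Product: 5, trimethyl{4-[(4R,5S)-2,2-dimethyl-5-vinyl-1,3-dioxolan-4-yl]but-1-yn-1-yl}silane
Conditions: Tf2O, 2,6-lutidine, CH2Cl2, −78 °C; crude triflate added to 4/n-BuLi, THF–DMPU, −78 → −30 °C
Reagents that add atoms: none beyond 4 (Tf2O only activates)
Why: SN2 displacement of a primary triflate by the propargylic lithium of TMS-propyne gives the 1,7-enyne carbon chain; no stereocentre is involved.

**Step 4**
Reactants: 5
Product: 6, (4R,5S)-4-(but-3-yn-1-yl)-2,2-dimethyl-5-vinyl-1,3-dioxolane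
Conditions: K2CO3, MeOH, rt
Reagents that add atoms: none
Why: Base-mediated protodesilylation of the alkynylsilane.

**Step 5**
Reactants: 6
Product: 7, (3aS,7aR)-2,2-dimethyl-5-vinyl-3a,6,7,7a-tetrahydro-1,3-benzodioxole
Conditions: Grubbs II (5 mol %), ethylene (1 atm), CH2Cl2, rt → 40 °C
Reagents that add atoms: none net (ethylene, C=C, is a promoter and may exchange the terminal CH2)
Why: Ring-closing enyne metathesis (exo mode, under ethylene) forms the C1′=C2′ ring alkene with the allylic oxygen at C3′ and leaves a 1-vinyl handle.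

**Step 6**
Reactants: 7; 8, (Z)-but-2-ene-1,4-diol (4 equiv)
Product: 9, (E)-3-[(3aS,7aR)-2,2-dimethyl-3a,6,7,7a-tetrahydro-1,3-benzodioxol-5-yl]prop-2-en-1-ol
Conditions: Hoveyda–Grubbs II (5 mol %), CH2Cl2, 40 °C
Reagents that add atoms: none beyond 8 (adds =CH–CH2OH)
Why: Cross-metathesis occurs only at the terminal vinyl group (the ring alkene is trisubstituted), and the conjugated E-dienol is the thermodynamic product.

**Step 7**
Reactants: 9
Product: 10, {(2S,3S)-3-[(3aS,7aR)-2,2-dimethyl-3a,6,7,7a-tetrahydro-1,3-benzodioxol-5-yl]oxiran-2-yl}methanol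
Conditions: Ti(OiPr)4 (10 mol %), L-(+)-DIPT (12 mol %), TBHP, 4 Å MS, CH2Cl2, −25 °C
Reagents that add atoms: tert-butyl hydroperoxide, CC(C)(C)OO (adds O)
Why: Sharpless asymmetric epoxidation under reagent control; L-(+)-tartrate gives the (2S,3S)-epoxide of an E-allylic alcohol (same sense as cinnamyl alcohol), and only the hydroxyl-directed alkene reacts.

**Step 8**
Reactants: 11, dihydroconiferyl alcohol [3-(4-hydroxy-3-methoxyphenyl)propan-1-ol]
Product: 12, 3-(3-bromo-4-hydroxy-5-methoxyphenyl)propan-1-ol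
Conditions: NBS (1.0 equiv), cat. i-Pr2NH, CH2Cl2, 0 °C
Reagents that add atoms: N-bromosuccinimide, O=C1CCC(=O)N1Br (adds Br)
Why: Electrophilic aromatic bromination ortho to the free phenol (para position blocked), as for vanillin → 5-bromovanillin.

**Step 9**
Reactants: 12
Product: 13, 2-bromo-4-[3-(tert-butyldimethylsilyloxy)propyl]-6-methoxyphenol
Conditions: TBSCl (2.3 equiv), imidazole, DMF, rt; then K2CO3, MeOH, rt (one pot)
Reagents that add atoms: TBSCl, CC(C)(C)[Si](C)(C)Cl
Why: Bis-silylation followed by selective methanolysis of the far more labile aryl silyl ether leaves only the primary TBS ether.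

**Step 10**
Reactants: 10; 13 (1.3 equiv)
Product: 14, (2S,3R)-3-{2-bromo-4-[3-(TBS-oxy)propyl]-6-methoxyphenoxy}-3-[(3aS,7aR)-2,2-dimethyl-3a,6,7,7a-tetrahydro-1,3-benzodioxol-5-yl]propane-1,2-diol
Conditions: Cs2CO3 (0.3 equiv), DMF, 70 °C
Reagents that add atoms: none
Why: Phenoxide SN2 opening of the 2,3-epoxy alcohol at C3, the allylically activated carbon, with inversion (3S → 3R) sets the future C2; catalytic base in DMF keeps alkoxide low and suppresses Payne rearrangement.

**Step 11**
Reactants: 14
Product: 15, (S)-2-{(R)-[2-bromo-4-(3-(TBS-oxy)propyl)-6-methoxyphenoxy][(3aS,7aR)-2,2-dimethyl-3a,6,7,7a-tetrahydro-1,3-benzodioxol-5-yl]methyl}oxirane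
Conditions: TsCl (1.05 equiv), Bu2SnO (2 mol %), Et3N, CH2Cl2, 0 °C → rt; then K2CO3, MeOH, rt
Reagents that add atoms: none
Why: Stannylene-directed tosylation of the primary OH and 3-exo-tet Williamson closure move the epoxide to the terminus with retention at the secondary carbinol.

**Step 12**
Reactants: 15
Product: 16, {(2S,3R)-5-[3-(TBS-oxy)propyl]-2-[(3aS,7aR)-2,2-dimethyl-3a,6,7,7a-tetrahydro-1,3-benzodioxol-5-yl]-7-methoxy-2,3-dihydrobenzofuran-3-yl}methanol
Conditions: t-BuLi (2.05 equiv), THF, −78 °C, then → 0 °C (no Mg salts)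
Reagents that add atoms: none
Why: Br–Li exchange then Parham 5-exo-tet cyclization: the aryllithium opens the terminal epoxide at its internal carbon with inversion, forming C3–C3a and revealing CH2OH; with the earlier inversion at C2 this is net syn addition across the E-alkene, so the ring is 2,3-trans (2S,3R).

**Step 13**
Reactants: 16
Product: 17, target
Conditions: AcOH–THF–H2O (3:1:1), 45 °C
Reagents that add atoms: none
Why: Mild acid hydrolysis removes the acetonide and the primary TBS ether together without ionising the allylic aryl ether.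

## Compound list

1 | (−)-2,3-O-isopropylidene-D-erythronolactone, (3aR,6aR) | CC1(C)O[C@@H]2COC(=O)[C@@H]2O1 | starting material
2 | 2,3-O-isopropylidene-D-erythrofuranose | CC1(C)O[C@@H]2COC(O)[C@@H]2O1 | intermediate
3 | [(4R,5S)-2,2-dimethyl-5-vinyl-1,3-dioxolan-4-yl]methanol | C=C[C@@H]1OC(C)(C)O[C@@H]1CO | intermediate
4 | 1-(trimethylsilyl)propyne | CC#C[Si](C)(C)C | starting material
5 | trimethyl{4-[(4R,5S)-2,2-dimethyl-5-vinyl-1,3-dioxolan-4-yl]but-1-ynyl}silane | C=C[C@@H]1OC(C)(C)O[C@@H]1CCC#C[Si](C)(C)C | intermediate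
6 | (4R,5S)-4-(but-3-ynyl)-2,2-dimethyl-5-vinyl-1,3-dioxolane | C=C[C@@H]1OC(C)(C)O[C@@H]1CCC#C | intermediate
7 | (3aS,7aR)-2,2-dimethyl-5-vinyl-3a,6,7,7a-tetrahydro-1,3-benzodioxole | C=CC1=C[C@@H]2OC(C)(C)O[C@@H]2CC1 | intermediate
8 | (Z)-but-2-ene-1,4-diol | OC/C=C\CO | starting material
9 | (E)-3-[(3aS,7aR)-2,2-dimethyl-3a,6,7,7a-tetrahydro-1,3-benzodioxol-5-yl]prop-2-en-1-ol | OC/C=C/C1=C[C@@H]2OC(C)(C)O[C@@H]2CC1 | intermediate
10 | (2S,3S)-epoxy alcohol of 9 | OC[C@@H]1O[C@H]1C3=C[C@@H]2OC(C)(C)O[C@@H]2CC3 | intermediate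
11 | dihydroconiferyl alcohol | COc1cc(CCCO)ccc1O | starting material
12 | 3-(3-bromo-4-hydroxy-5-methoxyphenyl)propan-1-ol | COc1cc(CCCO)cc(Br)c1O | intermediate
13 | 2-bromo-4-[3-(TBS-oxy)propyl]-6-methoxyphenol | COc1cc(CCCO[Si](C)(C)C(C)(C)C)cc(Br)c1O | intermediate
14 | (2S,3R)-3-aryloxy-3-cyclohexenyl-propane-1,2-diol | OC[C@H](O)[C@H](Oc1c(Br)cc(CCCO[Si](C)(C)C(C)(C)C)cc1OC)C3=C[C@@H]2OC(C)(C)O[C@@H]2CC3 | intermediate
15 | (S)-oxirane bearing the (R)-aryloxy(cyclohexenyl)methyl group | C4O[C@@H]4[C@H](Oc1c(Br)cc(CCCO[Si](C)(C)C(C)(C)C)cc1OC)C3=C[C@@H]2OC(C)(C)O[C@@H]2CC3 | intermediate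
16 | TBS/acetonide-protected (2S,3R)-dihydrobenzofuran | COc1cc(CCCO[Si](C)(C)C(C)(C)C)cc2c1O[C@H](C3=C[C@@H]4OC(C)(C)O[C@@H]4CC3)[C@H]2CO | intermediate
17 | (1R,2S)-4-[(2S,3R)-3-(hydroxymethyl)-5-(3-hydroxypropyl)-7-methoxy-2,3-dihydrobenzofuran-2-yl]cyclohex-3-ene-1,2-diol | COc1cc(CCCO)cc2c1O[C@H](C1=C[C@H](O)[C@H](O)CC1)[C@H]2CO | target

## Totals

Total steps: 13. Longest linear sequence: 11 (1 → 2 → 3 → 5 → 6 → 7 → 9 → 10 → 14 → 15 → 16 → 17).

## Three steps most likely to fail

1. **Step 12 (Parham epoxide cyclization).** Risks are 6-endo attack at the CH2 terminus (giving a 3-chromanol), proton transfer from the allylic O–CH, and slow closure at a hindered secondary carbon. Fallback: drop the anionic closure. Corey–Winter deoxygenation of diol 14 gives the allyl aryl ether ArO–CH(R)–CH=CH2; aryl-radical 5-exo-trig cyclization with TEMPO (or O2) trapping of the primary radical, then N–O/O–O reduction, gives the trans 3-hydroxymethyl ring.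

2. **Step 10 (phenoxide opening at C3).** Risks are attack at C1 after Payne rearrangement, SN2′ at the ring carbon, and a sluggish 2,6-disubstituted phenoxide. Fallback: form C2–O by Ir/phosphoramidite branched-selective asymmetric allylic etherification of the methyl carbonate of 9 with 13. This gives the same allyl aryl ether as in fallback 1, which is closed by the radical cyclization.

3. **Step 6 (cross-metathesis on a conjugated diene).** Risks are low conversion, E/Z mixtures and diene homodimer. Fallback: fix the E-alkene by olefination instead of metathesis. From the iodide of 3, Keck radical allylation with ethyl 2-[(tributylstannyl)methyl]acrylate and diene RCM give the cyclohexene ester; DIBAL, MnO2, HWE with triethyl phosphonoacetate and DIBAL then give 9.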